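**Retrosynthetic overview**
1. The last operation is a global hydrogenolysis of six benzyl groups, with no skeletal change.
2. The key disconnection is the ester C–O bond between a cyclobutane carboxyl and the carbinol oxygen of (R)-danshensu. The acid partner is then an achiral, meso, all-trans diacid whose mirror plane runs through the two aryl-bearing carbons. Forming this one C–O bond therefore also fixes the absolute configuration of all four ring centres.
3. The meso diacid comes from an all-cis diaryl amide ester by double epimerisation and hydrolysis. The two aryl groups come from two successive directed C–H arylations.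
4. Only the cyclobutane ring is built, and it is built first, by 4π photocyclisation of methyl coumalate followed by hydrogenation. The benzene rings are bought.

Assumption: 1,2-bis(benzyloxy)-4-iodobenzene and sodium (R)-danshensu are taken as catalogue chemicals, and racemic intermediates are drawn as one enantiomer.

**Step 1**
Reactants: 1 methyl coumalate; 2 8-aminoquinoline
Product: 5 methyl cis-3-(quinolin-8-ylcarbamoyl)cyclobutane-1-carboxylate, via photopyrone 3 (not isolated), via cis acid ester 4 (not isolated)
Conditions: hν (medium-pressure Hg lamp, Pyrex), CH2Cl2, 15 °C; then H2 (1 atm), Pt/C, rt; then 2, EDC, rt (one pot)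
Reagents that add atoms: none
Why: 4π electrocyclisation of the 2-pyrone gives the bicyclic β-lactone; hydrogenolysis of its allylic C–O bond and hydrogenation of the cyclobutene anti to the carboxyl leave acid and ester cis; carbodiimide amidation then installs the bidentate directing group, a sequence known on this substrate.

**Step 2**
Reactants: 5 methyl cis-3-(quinolin-8-ylcarbamoyl)cyclobutane-1-carboxylate; 6 1,2-bis(benzyloxy)-4-iodobenzene
Product: 7 methyl all-cis-2-[3,4-bis(benzyloxy)phenyl]-3-(quinolin-8-ylcarbamoyl)cyclobutane-1-carboxylate (racemic)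
Conditions: Pd(OAc)2 (10 mol %), AgOAc (1.5 equiv), HFIP, 90 °C; 5 in two-fold excess over 6, surplus 5 recovered
Reagents that add atoms: none
Why: In this aminoquinoline-directed β-C(sp3)–H arylation (divalent/tetravalent palladium cycle) the palladacycle can form only with a methylene C–H cis to the amide, so the aryl group enters cis to amide and ester, and the excess of 5 suppresses double arylation.

**Step 3**
Reactants: 7 monoaryl amide ester; 8 1-(benzyloxy)-4-iodobenzene
Product: 9 methyl all-cis-2-[3,4-bis(benzyloxy)phenyl]-4-[4-(benzyloxy)phenyl]-3-(quinolin-8-ylcarbamoyl)cyclobutane-1-carboxylate (racemic)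
Conditions: Pd(OAc)2 (15 mol %), AgOAc (2 equiv), 8 (3 equiv), toluene, 110 °C
Reagents that add atoms: none
Why: A second directed C(sp3)–H arylation at the remaining methylene again delivers the aryl group cis to the amide, which places the two aryl groups cis to each other; double arylation to all-cis cyclobutanes is known for this amide class.

**Step 4**
Reactants: 9 all-cis diaryl amide ester
Product: 11 meso-(1R,2r,3S,4r)-2-[4-(benzyloxy)phenyl]-4-[3,4-bis(benzyloxy)phenyl]cyclobutane-1,3-dicarboxylic acid (both CO2H on one face and both aryl groups on the other), via all-trans amide ester 10 (not isolated)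
Conditions: NaOMe (3 equiv), MeOH/THF, 65 °C; then NaOH (10 equiv), H2O, 125 °C (sealed tube); aq HCl work-up
Reagents that add atoms: sodium hydroxide, [Na+].[OH-]
Why: Enolate epimerisation at the two carbonyl-bearing carbons relieves the all-cis strain and gives the thermodynamic all-trans isomer; saponification and amide hydrolysis follow, the non-acidic aryl-bearing centres stay fixed, and racemic 9 converges on the single achiral meso diacid.

**Step 5**
Reactants: 12 sodium (R)-danshensu
Product: 13 benzyl (2R)-3-[3,4-bis(benzyloxy)phenyl]-2-hydroxypropanoate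
Conditions: BnBr (3.2 equiv), K2CO3 (2.2 equiv), DMF, rt
Reagents that add atoms: benzyl bromide, BrCc1ccccc1
Why: In this Williamson and carboxylate O-alkylation, carbonate ionises only the phenols and the carboxylate is already ionised, so the secondary alcohol and its chiral-pool stereocentre are untouched.

**Step 6**
Reactants: 11 meso diacid (1.5 equiv); 13 tribenzyl (R)-danshensu (1.0 equiv)
Product: 15 (1R,2R,3S,4S)-3-({(2R)-1-(benzyloxy)-3-[3,4-bis(benzyloxy)phenyl]-1-oxopropan-2-yl}oxycarbonyl)-2-[4-(benzyloxy)phenyl]-4-[3,4-bis(benzyloxy)phenyl]cyclobutane-1-carboxylic acid, via mixed pivalic anhydride 14 (not isolated)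
Conditions: Piv2O (1.1 equiv), i-Pr2NEt (2.5 equiv), benzotetramisole (10 mol %) of the enantiomeric series that gives 15, CH2Cl2, 0 °C to rt; chromatography, surplus 11 recovered
Reagents that add atoms: pivalic anhydride, CC(C)(C)C(=O)OC(=O)C(C)(C)C (its pivaloyl group is present only in intermediate 14)
Why: Proposed new method: desymmetrising mono-esterification of a meso 1,3-diacid by a chiral isothiourea. Pivalic anhydride reversibly activates either enantiotopic carboxylate as 14; a cyclic anhydride cannot form because it would force the two aryl groups into a 1,3-diaxial clash. The catalyst attacks the less hindered ring acyl carbon and gives two diastereomeric acyl-isothiouronium ions, each with C=O locked syn to sulfur and one face shielded by the catalyst phenyl. These ions present either the 4-benzyloxyphenyl flank or the broader, more electron-rich 3,4-bis(benzyloxy)phenyl flank to the face on which the alcohol arrives. Alcohol 13 belongs to the 2-hydroxy-ester class, whose ester carbonyl docks on the cationic catalyst, so its approach geometry is fixed. The faster ion is drained while the pool re-equilibrates by anhydride exchange. The minor diastereomer still carries the fast-reacting carboxyl and is removed preferentially as the diester, which raises the d.r. of 15. Acylation at oxygen retains the (R)-carbinol centre, and selecting the carboxyl on the S-configured ring carbon fixes the ring as 1R,2R,3S,4S. The closest known reaction types are the isothiourea-catalysed kinetic resolution of 2-hydroxy esters and of α-branched acids through pivalic mixed anhydrides, and the alkaloid-catalysed alcoholysis of meso cyclic anhydrides.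

**Step 7**
Reactants: 15 hexabenzyl monoester acid
Product: 16 (1R,2R,3S,4S)-3-{[(1R)-1-carboxy-2-(3,4-dihydroxyphenyl)ethoxy]carbonyl}-4-(3,4-dihydroxyphenyl)-2-(4-hydroxyphenyl)cyclobutane-1-carboxylic acid (target)
Conditions: H2 (1 atm), Pd/C (10 wt %), THF/MeOH, rt; work-up under argon
Reagents that add atoms: none
Why: Catalytic hydrogenolysis cleaves the five benzyl ethers and the benzyl ester under neutral conditions that touch neither the homobenzylic ester C–O bond, the cyclobutane nor any stereocentre.

**Compound list**
1 | methyl coumalate (methyl 2-oxo-2H-pyran-5-carboxylate) | COC(=O)C1=COC(=O)C=C1 | starting material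
2 | 8-aminoquinoline | Nc1cccc2cccnc12 | starting material
3 | methyl 3-oxo-2-oxabicyclo[2.2.0]hex-5-ene-6-carboxylate (photopyrone, racemic) | COC(=O)C1=C[C@H]2[C@@H]1OC2=O | intermediate
4 | cis-3-(methoxycarbonyl)cyclobutane-1-carboxylic acid | COC(=O)[C@H]1C[C@@H](C(=O)O)C1 | intermediate
5 | methyl cis-3-(quinolin-8-ylcarbamoyl)cyclobutane-1-carboxylate | COC(=O)[C@H]1C[C@@H](C(=O)Nc2cccc3cccnc23)C1 | intermediate
6 | 1,2-bis(benzyloxy)-4-iodobenzene | Ic1ccc(OCc2ccccc2)c(OCc2ccccc2)c1 | starting material
7 | all-cis monoaryl amide ester (racemic) | O=C(Nc2cccc3cccnc23)[C@H]1C[C@@H](C(=O)OC)[C@H]1c1ccc(OCc2ccccc2)c(OCc2ccccc2)c1 | intermediate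
8 | 1-(benzyloxy)-4-iodobenzene | Ic1ccc(OCc2ccccc2)cc1 | starting material
9 | all-cis diaryl amide ester (racemic) | O=C(Nc2cccc3cccnc23)[C@H]1[C@@H](c2ccc(OCc3ccccc3)cc2)[C@@H](C(=O)OC)[C@H]1c1ccc(OCc2ccccc2)c(OCc2ccccc2)c1 | intermediate
10 | all-trans diaryl amide ester (racemic) | O=C(Nc2cccc3cccnc23)[C@@H]1[C@@H](c2ccc(OCc3ccccc3)cc2)[C@H](C(=O)OC)[C@H]1c1ccc(OCc2ccccc2)c(OCc2ccccc2)c1 | intermediate
11 | meso all-trans diacid | O=C(O)[C@@H]1[C@@H](c2ccc(OCc3ccccc3)cc2)[C@H](C(=O)O)[C@H]1c1ccc(OCc2ccccc2)c(OCc2ccccc2)c1 | intermediate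
12 | sodium (2R)-3-(3,4-dihydroxyphenyl)-2-hydroxypropanoate | [Na+].[O-]C(=O)[C@H](O)Cc1ccc(O)c(O)c1 | starting material
13 | benzyl (2R)-3-[3,4-bis(benzyloxy)phenyl]-2-hydroxypropanoate | O[C@H](Cc1ccc(OCc2ccccc2)c(OCc2ccccc2)c1)C(=O)OCc1ccccc1 | intermediate
14 | mono mixed pivalic anhydride of 11 (forms at either carboxyl; the one that reacts on is drawn) | O=C(O)[C@@H]1[C@@H](c2ccc(OCc3ccccc3)cc2)[C@H](C(=O)OC(=O)C(C)(C)C)[C@H]1c1ccc(OCc2ccccc2)c(OCc2ccccc2)c1 | intermediate
15 | hexabenzyl monoester acid (1R,2R,3S,4S,2'R) | O=C(O)[C@@H]1[C@@H](c2ccc(OCc3ccccc3)cc2)[C@H](C(=O)O[C@H](Cc2ccc(OCc3ccccc3)c(OCc3ccccc3)c2)C(=O)OCc2ccccc2)[C@H]1c1ccc(OCc2ccccc2)c(OCc2ccccc2)c1 | intermediate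
16 | CNP0270917.1 | O=C(O)[C@@H]1[C@@H](c2ccc(O)cc2)[C@H](C(=O)O[C@H](Cc2ccc(O)c(O)c2)C(=O)O)[C@H]1c1ccc(O)c(O)c1 | target

**Step count**
- Total: 7 steps.
- Longest linear sequence: 6 steps (steps 1, 2, 3, 4, 6 and 7).

**Steps most likely to fail**

Step 6 (the proposed new step). The two carboxyls of 11 differ only in which flank carries the extra benzyloxy group, so the intrinsic selectivity may be low, and the sense of induction must be checked against the natural product. The fallback uses known chemistry, sets out from 11 and rejoins at 16.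
- 11 is mono-alkylated (BnBr 1 equiv, KHCO3, DMF; diacid and diester recycled) to the racemic mono-benzyl ester F1.
- Steglich esterification (EDC, DMAP) of F1 with 13 gives the wanted heptabenzyl diastereomer F2 and the unwanted heptabenzyl diastereomer F3.
- F2 and F3 are separated by chromatography or crystallisation.
- Hydrogenolysis of F2 under the step 7 conditions gives 16.

Step 3. Palladation on the crowded all-cis face of 7 may be slow. The fallback sets out from 7 and rejoins at 11.
- The ester carbon is epimerised first (KHMDS, THF, −78 °C, then proton quench) to the ester-epimerised monoaryl amide F4.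
- F4 is arylated with 8 under the same palladium and silver conditions, cis to the amide only, to give the diaryl amide ester F5, in which the ester is trans to both aryl groups.
- F5 is carried through the step 4 conditions to 11.

Step 4. The amide-bearing carbon may epimerise slowly, and the hindered amide may resist hydroxide. The fallback sets out from 9 and rejoins at 11.
- 9 is treated with NaOMe only and 10 is isolated.
- Boc2O and DMAP convert 10 into the N-Boc imide F6. Its α-proton is acidic enough for DBU to complete any missing epimerisation.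
- LiOH/H2O2 in THF/H2O at 0 °C to rt, followed by Na2SO3, cleaves the activated imide and the methyl ester to give 11.

**Further compounds**
F1 | step 6 | racemic mono-benzyl ester of 11 | O=C(OCc2ccccc2)[C@@H]1[C@@H](c2ccc(OCc3ccccc3)cc2)[C@H](C(=O)O)[C@H]1c1ccc(OCc2ccccc2)c(OCc2ccccc2)c1
F2 | step 6 | wanted heptabenzyl diastereomer (benzyl ester of 15) | O=C(OCc2ccccc2)[C@@H]1[C@@H](c2ccc(OCc3ccccc3)cc2)[C@H](C(=O)O[C@H](Cc2ccc(OCc3ccccc3)c(OCc3ccccc3)c2)C(=O)OCc2ccccc2)[C@H]1c1ccc(OCc2ccccc2)c(OCc2ccccc2)c1
F3 | step 6 | unwanted heptabenzyl diastereomer (ring centres inverted) | O=C(OCc2ccccc2)[C@H]1[C@H](c2ccc(OCc3ccccc3)cc2)[C@@H](C(=O)O[C@H](Cc2ccc(OCc3ccccc3)c(OCc3ccccc3)c2)C(=O)OCc2ccccc2)[C@@H]1c1ccc(OCc2ccccc2)c(OCc2ccccc2)c1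
F4 | step 3 | ester-epimerised monoaryl amide (racemic; amide and aryl cis, ester trans) | O=C(Nc2cccc3cccnc23)[C@H]1C[C@H](C(=O)OC)[C@H]1c1ccc(OCc2ccccc2)c(OCc2ccccc2)c1
F5 | step 3 | diaryl amide ester (racemic; amide cis to both aryl groups, ester trans) | O=C(Nc2cccc3cccnc23)[C@H]1[C@@H](c2ccc(OCc3ccccc3)cc2)[C@H](C(=O)OC)[C@H]1c1ccc(OCc2ccccc2)c(OCc2ccccc2)c1
F6 | step 4 | N-Boc imide of 10 (racemic) | O=C(N(C(=O)OC(C)(C)C)c2cccc3cccnc23)[C@@H]1[C@@H](c2ccc(OCc3ccccc3)cc2)[C@H](C(=O)OC)[C@H]1c1ccc(OCc2ccccc2)c(OCc2ccccc2)c1
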